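In longipinane numbering the cyclobutane C4–C5–C11–C10 supplies the two one-carbon bridges (C5, C10) of a bicyclo[3.1.1]heptane whose six-membered ring runs through C1–C3, and C5 bears only H and C6, so C5 can start as a ketene-type carbonyl. The route rests on one intramolecular crossed keteniminium–alkene [2+2] that forms C5–C11 and C4–C10, closes both rings and sets C4, C10 and C11 from the chain centres. Its precursor is an open-chain N,N-dimethylamide with the C3 methyl centre, a temporary C1 silyloxy centre and an E trisubstituted C11=C10 alkene. The cyclobutanone carbonyl, 1,3-cis to C9, then anchors the seven-membered ring by a double aldol and is removed by radical deoxygenation.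

Key step: step 9

Remark on numbering: longipinane numbering is used for chain and ring compounds alike (C1 future ketone carbon, C2 CH2, C3 methyl-bearing CH, C4 and C11 cyclobutane CH joined by C1–C3, C5 cyclobutane carbon next to gem-dimethyl C6, C7–C9 oxygenated carbons, C10 methylated quaternary carbon). "Top face" is the cyclobutane face carrying the C1–C3 bridge, and the two sides of the seven-membered ring are named after the cyclobutane CH they face (C11 side, C4 side).

Assumption: in step 1 the quinine-derived catalyst series is taken to give the R half-ester (the quinidine-derived pseudoenantiomer is used if the sense is the opposite), and the catalyst enantiomers of steps 6 and 14 follow the usual large/small model of oxazaborolidine reductions.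

Step 1
Reactants: 1 3-methylglutaric anhydride
Product: 2 (3R)-5-methoxy-3-methyl-5-oxopentanoic acid
Conditions: MeOH, hydroquinine anthraquinone-1,4-diyl diether [(DHQ)2AQN] (cat.), Et2O, −40 °C
Reagents that add atoms: methanol, CO
Why: Enantioselective alcoholysis of a meso anhydride under general-base catalysis by the cinchona alkaloid ether differentiates the two enantiotopic carbonyl groups and sets C3.

Step 2
Reactants: 3 propargyl alcohol
Product: 5 (E)-3-iodo-2-methylprop-2-en-1-ol, via alkenylalane 4 (not isolated)
Conditions: Me3Al, Cp2ZrCl2 (cat.), CH2Cl2, 0 °C → rt; then I2, THF, −30 °C; aq. K2CO3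
Reagents that add atoms: trimethylaluminium, C[Al](C)C; iodine, II
Why: Zirconium-catalysed syn carboalumination of the alkyne (Negishi methylalumination) puts methyl on the internal and aluminium on the terminal carbon, and iodinolysis of the C–Al bond with retention gives the E iodide.

Step 3
Reactants: 5 (E)-3-iodo-2-methylprop-2-en-1-ol
Product: 6 tert-butyl{[(E)-3-iodo-2-methylprop-2-en-1-yl]oxy}dimethylsilane
Conditions: TBSCl, imidazole, CH2Cl2, 0 °C → rt
Reagents that add atoms: tert-butyldimethylsilyl chloride, CC(C)(C)[Si](C)(C)Cl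
Why: Standard silylation of a primary allylic alcohol gives an ether that tolerates the organometallic and cationic steps ahead.

Step 4
Reactants: 2 (3R)-5-methoxy-3-methyl-5-oxopentanoic acid
Product: 7 methyl (3S)-5-chloro-3-methyl-5-oxopentanoate (same spatial arrangement as 2; the descriptor changes only through CIP priorities)
Conditions: (COCl)2, DMF (cat.), CH2Cl2, 0 °C → rt; concentrate and use crude
Reagents that add atoms: oxalyl chloride, ClC(=O)C(Cl)=O
Why: Acid chloride formation through the chloroiminium catalyst at room temperature leaves the methyl ester and the β-stereocentre untouched, since the centre could only be lost by closure back to the meso anhydride, which needs heat.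

Step 5
Reactants: 6 tert-butyl{[(E)-3-iodo-2-methylprop-2-en-1-yl]oxy}dimethylsilane; 7 methyl (3S)-5-chloro-3-methyl-5-oxopentanoate
Product: 10 methyl (3R,6E)-8-[(tert-butyldimethylsilyl)oxy]-3,7-dimethyl-5-oxooct-6-enoate (chain C1–C8 = longipinane C5, C4, C3, C2, C1, C11, C10, C9), via alkenyllithium 8 (not isolated), via alkenylzinc chloride 9 (not isolated)
Conditions: tBuLi (2 equiv), Et2O, −78 °C; ZnCl2, THF, −78 → 0 °C; then 7, Pd(PPh3)4 (cat.), THF, 0 °C → rt
Reagents that add atoms: none
Why: Iodine–lithium exchange and transmetalation to zinc retain the alkene geometry, and zerovalent palladium couples the acid chloride with the alkenylzinc (Negishi acylation) without attack on the methyl ester.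

Step 6
Reactants: 10 methyl (3R,6E)-8-[(tert-butyldimethylsilyl)oxy]-3,7-dimethyl-5-oxooct-6-enoate
Product: 11 methyl (3R,5S,6E)-8-[(tert-butyldimethylsilyl)oxy]-5-hydroxy-3,7-dimethyloct-6-enoate
Conditions: (R)-2-methyl-CBS-oxazaborolidine [(R)-1-methyl-3,3-diphenyltetrahydro-1H,3H-pyrrolo[1,2-c][1,3,2]oxazaborole] (cat.), catecholborane, toluene, −78 °C; aq. NaOH wash
Reagents that add atoms: none
Why: Corey–Bakshi–Shibata 1,2-reduction of an enone in which the alkenyl group acts as the large substituent, so the R catalyst delivers hydride to give the S carbinol at C1, the centre that will steer the cycloaddition.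

Step 7
Reactants: 11 methyl (3R,5S,6E)-8-[(tert-butyldimethylsilyl)oxy]-5-hydroxy-3,7-dimethyloct-6-enoate
Product: 12 (3R,5S,6E)-8-[(tert-butyldimethylsilyl)oxy]-5-hydroxy-N,N,3,7-tetramethyloct-6-enamide
Conditions: Me3Al, Me2NH (THF solution), toluene, 0 °C → 40 °C (excess reagent for the free OH); aq. potassium sodium tartrate (KNaC4H4O6) work-up
Reagents that add atoms: dimethylamine, CNC
Why: Aminolysis of the unhindered ester by the aluminium amide made in the flask (Weinreb-type amidation) gives the tertiary amide, and any lactonisation of the δ-hydroxy ester beforehand is harmless because the same reagent opens the ring to the same product.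

Step 8
Reactants: 12 (3R,5S,6E)-8-[(tert-butyldimethylsilyl)oxy]-5-hydroxy-N,N,3,7-tetramethyloct-6-enamide
Product: 13 (3R,5S,6E)-8-[(tert-butyldimethylsilyl)oxy]-N,N,3,7-tetramethyl-5-[(triisopropylsilyl)oxy]oct-6-enamide
Conditions: iPr3SiOTf, 2,6-lutidine, CH2Cl2, −78 → 0 °C
Reagents that add atoms: triisopropylsilyl triflate, CC(C)[Si](OS(=O)(=O)C(F)(F)F)(C(C)C)C(C)C
Why: Silyl triflate silylation of the secondary allylic alcohol installs a bulky group that makes the C1 oxygen a poor nucleophile towards the cationic intermediates of the next step and can later be distinguished from the primary TBS ether.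

Step 9
Reactants: 13 (3R,5S,6E)-8-[(tert-butyldimethylsilyl)oxy]-N,N,3,7-tetramethyl-5-[(triisopropylsilyl)oxy]oct-6-enamide
Product: 16 7-[(tert-butyldimethylsilyloxy)methyl]-4,7-dimethyl-2-[(triisopropylsilyl)oxy]bicyclo[3.1.1]heptan-6-one (bicycle C1–C7 = longipinane C11, C1, C2, C3, C4, C5, C10; silyloxy at C1 and methyl at C3 both on the side of the C5 carbonyl bridge; C10 methyl syn to the C1–C3 bridge; CH2OTBS on the opposite face), via keteniminium triflate 14 (not isolated), via cyclobutaniminium triflate 15 (not isolated)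
Conditions: Tf2O, 2,4,6-collidine, ClCH2CH2Cl, −20 °C → 80 °C; then aq. NaHCO3, rt
Reagents that add atoms: water, O
Why: Triflic anhydride turns the amide into an α-triflyloxy enamine that ionises to keteniminium ion 14, whose central carbon C5 bonds to the less substituted alkene carbon C11 while the charge building at tertiary C10 is quenched by the enamine carbon C4, and water then hydrolyses cyclobutaniminium salt 15 to the ketone. This is the intramolecular keteniminium–alkene [2+2] cycloaddition in its crossed mode, known for 6-alkenoic amides (and the corresponding ketenes) whose alkene is more substituted at the distal carbon, which give 7,7-disubstituted bicyclo[3.1.1]heptan-6-ones with retention of alkene geometry. The six-membered ring C5–C4–C3–C2–C1–C11 closes through C5–C11 (6-exo with respect to the alkene, chair-like) and the cyclobutane C4–C5–C11–C10 closes through C4–C10, so C5 and C10 become the two one-carbon bridges. C4 and C11 follow from the alkene face that is attacked: allylic 1,3-strain keeps the C1 hydrogen in the alkene plane facing the cis methyl on C10, the tether can then reach only one face, and the C1 silyloxy group and the C3 methyl both end up on the C5 side, away from that methyl (the two chain centres reinforce each other); C10 is fixed by the E geometry through suprafacial addition, its methyl syn to the C1–C3 bridge and C9 on the other face beside the new carbonyl. The step needs crossed rather than fused regiochemistry, which the tertiary cation site at C10 (against a secondary, oxygen-deactivated C11) secures, and it needs the C1 oxygen to stay out of the reaction, for which the triisopropylsilyl group and the hindered base are chosen.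

Step 10
Reactants: 16 7-[(tert-butyldimethylsilyloxy)methyl]-4,7-dimethyl-2-[(triisopropylsilyl)oxy]bicyclo[3.1.1]heptan-6-one
Product: 17 7-(hydroxymethyl)-4,7-dimethyl-2-[(triisopropylsilyl)oxy]bicyclo[3.1.1]heptan-6-one (stereochemistry as in 16)
Conditions: HF·pyridine, pyridine, THF, 0 °C → rt
Reagents that add atoms: none
Why: Buffered fluoride cleaves the primary TBS ether much faster than the hindered secondary TIPS ether and, unlike acidic methanol, cannot ketalise the cyclobutanone.

Step 11
Reactants: 17 7-(hydroxymethyl)-4,7-dimethyl-2-[(triisopropylsilyl)oxy]bicyclo[3.1.1]heptan-6-one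
Product: 18 4,7-dimethyl-6-oxo-2-[(triisopropylsilyl)oxy]bicyclo[3.1.1]heptane-7-carbaldehyde (numbering and stereochemistry as in 16; aldehyde carbon = C9)
Conditions: Dess–Martin periodinane, pyridine, CH2Cl2, rt
Reagents that add atoms: none
Why: Dess–Martin oxidation of a neopentyl primary alcohol gives an aldehyde on quaternary C10 that cannot enolise or epimerise.

Step 12
Reactants: 18 4,7-dimethyl-6-oxo-2-[(triisopropylsilyl)oxy]bicyclo[3.1.1]heptane-7-carbaldehyde; 19 3-methylbutan-2-one
Product: 23 5,9-dihydroxy-1-(triisopropylsilyloxy)longipinan-7-one (tertiary C5 hydroxyl on the top face; C9 carbinol as an epimer mixture), via lithium enolate 20 (not isolated), via lithium aldolate 21 (not isolated), via dilithio enolate 22 (not isolated)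
Conditions: LiN(iPr)2 (1.1 equiv), 19, THF, −78 °C; add 18; then LiN(iPr)2 (1.5 equiv), −78 → −20 °C; aq. NH4Cl
Reagents that add atoms: none
Why: Directed aldol addition of the kinetic methyl-side enolate to the aldehyde (faster than to the hindered cyclobutanone) forms C8–C9, the resulting β-oxido ketone is then deprotonated away from the alkoxide at the isopropyl carbon (aldolate dianion regiochemistry), and this enolate closes C5–C6 by intramolecular aldol onto the strained cyclobutanone from the face that carries C9, so the new hydroxyl must point to the top face.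

Step 13
Reactants: 23 5,9-dihydroxy-1-(triisopropylsilyloxy)longipinan-7-one
Product: 25 5-hydroxy-1-(triisopropylsilyloxy)longipin-8-en-7-one, via C9 mesylate 24 (not isolated)
Conditions: MsCl, Et3N, CH2Cl2, 0 °C; then DBU, rt
Reagents that add atoms: none
Why: Only the secondary C9 hydroxyl is sulfonylated (the tertiary C5 hydroxyl is inert and cannot eliminate, C6 being quaternary and C4 and C11 bridgeheads), and E1cB elimination through the C8 enolate converges both C9 epimers on the ring-constrained cis enone.

Step 14
Reactants: 25 5-hydroxy-1-(triisopropylsilyloxy)longipin-8-en-7-one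
Product: 26 (7R)-1-(triisopropylsilyloxy)longipin-8-ene-5,7-diol (C7 hydroxyl on the C4 side)
Conditions: (S)-2-methyl-CBS-oxazaborolidine [(S)-1-methyl-3,3-diphenyltetrahydro-1H,3H-pyrrolo[1,2-c][1,3,2]oxazaborole] (0.5 equiv), BH3·SMe2 (excess, the free hydroxyl consumes hydride), THF, −20 → 0 °C; MeOH quench
Reagents that add atoms: none
Why: Corey–Bakshi–Shibata reduction under reagent control, needed because the C11 and C4 sides of the C7 carbonyl are related by a pseudo-mirror plane through C5 and C10 and the cage gives little bias; boron binds the lone pair next to the vinylic C8–H, away from quaternary C6, and the S catalyst then gives the 7R carbinol.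

Step 15
Reactants: 26 (7R)-1-(triisopropylsilyloxy)longipin-8-ene-5,7-diol
Product: 27 (7R)-7-(methoxymethoxy)-1-(triisopropylsilyloxy)longipin-8-en-5-ol
Conditions: MOMCl, iPr2NEt, Bu4NI (cat.), CH2Cl2, 0 → 35 °C
Reagents that add atoms: chloromethyl methyl ether, COCCl
Why: Alkylation with the small chloromethyl ether under amine base takes the secondary allylic hydroxyl and leaves the hindered tertiary cyclobutanol free for the deoxygenation.

Step 16
Reactants: 27 (7R)-7-(methoxymethoxy)-1-(triisopropylsilyloxy)longipin-8-en-5-ol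
Product: 28 methyl oxalate of 27 at the C5 oxygen [methyl (7R)-7-(methoxymethoxy)-1-(triisopropylsilyloxy)longipin-8-en-5-yl oxalate]
Conditions: ClC(O)CO2Me, DMAP, pyridine, CH2Cl2, 0 °C → rt
Reagents that add atoms: methyl chlorooxoacetate, COC(=O)C(=O)Cl
Why: DMAP-catalysed acylation by a small, very electrophilic acid chloride reaches the crowded tertiary hydroxyl under neutral conditions, which avoids the potassium alkoxide of a xanthate synthesis and with it migration of the neighbouring C1 silyl group.

Step 17
Reactants: 28 methyl oxalate of 27 at the C5 oxygen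
Product: 29 (7R)-7-(methoxymethoxy)-1-(triisopropylsilyloxy)longipin-8-ene (C5–H on the top face)
Conditions: Bu3SnH (excess, high concentration), azobisisobutyronitrile (cat.), toluene, 110 °C
Reagents that add atoms: none
Why: Barton-type radical deoxygenation of a tertiary methyl oxalate gives the bridgehead cyclobutyl radical at C5, which cannot invert because C5 is a ring-fusion atom and so takes hydrogen on its only open face, and a high stannane concentration lets hydrogen transfer outrun β-scission of the C6–C7 bond.

Step 18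
Reactants: 29 (7R)-7-(methoxymethoxy)-1-(triisopropylsilyloxy)longipin-8-ene
Product: 30 (7R)-7-(methoxymethoxy)longipin-8-en-1-ol
Conditions: Bu4NF, THF, rt → 45 °C; aq. NH4Cl
Reagents that add atoms: none
Why: Fluoride cleaves the silyl ether and leaves the acetal and the alkene untouched, and it is safe only now because with the C5 oxygen gone the future C1 ketone can no longer undergo a retro-aldol opening of the cyclobutane.

Step 19
Reactants: 30 (7R)-7-(methoxymethoxy)longipin-8-en-1-ol
Product: 31 (7R)-7-(methoxymethoxy)longipin-8-en-1-one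
Conditions: Dess–Martin periodinane, NaHCO3, CH2Cl2, rt
Reagents that add atoms: none
Why: Mild oxidation of the secondary alcohol gives the C1 ketone, whose only stereogenic α-carbon (C11) is a bridgehead and cannot epimerise.

Step 20
Reactants: 31 (7R)-7-(methoxymethoxy)longipin-8-en-1-one
Product: 32 8,9-dihydroxy-7-(methoxymethoxy)longipinan-1-one (C8 and C9 hydroxyls on the C11 side, C7 oxygen on the C4 side)
Conditions: OsO4 (cat.), N-methylmorpholine N-oxide, acetone/H2O, rt
Reagents that add atoms: osmium tetroxide (oxygen carrier), O=[Os](=O)(=O)=O; N-methylmorpholine N-oxide (terminal oxidant), C[N+]1([O-])CCOCC1; water, O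
Why: Catalytic osmylation adds both oxygens to the same face of the cis alkene and follows the usual preference for attack anti to an allylic alkoxy group, here the C7 ether, which sets C8 and C9 cis to each other and trans to the C7 oxygen.

Step 21
Reactants: 32 8,9-dihydroxy-7-(methoxymethoxy)longipinan-1-one
Product: 33 7,8,9-trihydroxylongipinan-1-one (C7 hydroxyl on the C4 side, C8 and C9 hydroxyls on the C11 side)
Conditions: HCl (cat.), MeOH, 40 °C
Reagents that add atoms: none
Why: Acid-catalysed acetal exchange with methanol removes the methoxymethyl group without ionising any ring C–O bond, so the strained skeleton is not exposed to a carbocation.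

Step 22
Reactants: 34 angelic acid
Product: 35 angelic 2,4,6-trichlorobenzoic anhydride
Conditions: 2,4,6-trichlorobenzoyl chloride (1.0 equiv), Et3N (1.0 equiv), toluene, rt; Et3NHCl filtered off under argon, toluene solution used at once
Reagents that add atoms: 2,4,6-trichlorobenzoyl chloride, O=C(Cl)c1c(Cl)cc(Cl)cc1Cl
Why: The triethylammonium angelate is acylated by the aroyl chloride (first stage of a Yamaguchi esterification), and since neither a nucleophilic catalyst nor excess carboxylate is present the Z double bond is kept and little symmetrical anhydride forms.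

Step 23
Reactants: 33 7,8,9-trihydroxylongipinan-1-one; 35 angelic 2,4,6-trichlorobenzoic anhydride (three equivalents are consumed, one per hydroxyl)
Product: 36 7,8,9-tris(angeloyloxy)longipinan-1-one (target)
Conditions: 35 (6 equiv, toluene solution from step 22), toluene, 75 °C, no DMAP
Reagents that add atoms: angelic 2,4,6-trichlorobenzoic anhydride (second equivalent), C/C=C(/C)C(=O)OC(=O)c1c(Cl)cc(Cl)cc1Cl; angelic 2,4,6-trichlorobenzoic anhydride (third equivalent), C/C=C(/C)C(=O)OC(=O)c1c(Cl)cc(Cl)cc1Cl
Why: Thermal second stage of the Yamaguchi esterification, in which each of the three hydroxyls attacks the less hindered angeloyl carbonyl of one molecule of mixed anhydride (the aroyl carbonyl is shielded by two ortho chlorines) and 2,4,6-trichlorobenzoic acid leaves, run without a nucleophilic catalyst because such catalysts add reversibly to the enoate and isomerise Z to E (tiglate).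

Compound list
1 | 3-methylglutaric anhydride | CC1CC(=O)OC(=O)C1 | starting material
2 | (3R)-5-methoxy-3-methyl-5-oxopentanoic acid | COC(=O)C[C@H](C)CC(=O)O | intermediate
3 | propargyl alcohol | C#CCO | starting material
4 | alkenylalane, dimethyl[(E)-3-(dimethylaluminiooxy)-2-methylprop-1-enyl]aluminium | C[Al](C)/C=C(\C)CO[Al](C)C | intermediate
5 | (E)-3-iodo-2-methylprop-2-en-1-ol | I/C=C(\C)CO | intermediate
6 | tert-butyl{[(E)-3-iodo-2-methylprop-2-en-1-yl]oxy}dimethylsilane | I/C=C(\C)CO[Si](C)(C)C(C)(C)C | intermediate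
7 | methyl (3S)-5-chloro-3-methyl-5-oxopentanoate | COC(=O)C[C@H](C)CC(=O)Cl | intermediate
8 | alkenyllithium from 6 | [Li]/C=C(\C)CO[Si](C)(C)C(C)(C)C | intermediate
9 | alkenylzinc chloride from 8 | Cl[Zn]/C=C(\C)CO[Si](C)(C)C(C)(C)C | intermediate
10 | methyl (3R,6E)-8-[(tert-butyldimethylsilyl)oxy]-3,7-dimethyl-5-oxooct-6-enoate | COC(=O)C[C@H](C)CC(=O)/C=C(\C)CO[Si](C)(C)C(C)(C)C | intermediate
11 | methyl (3R,5S,6E)-8-[(tert-butyldimethylsilyl)oxy]-5-hydroxy-3,7-dimethyloct-6-enoate | COC(=O)C[C@H](C)C[C@H](O)/C=C(\C)CO[Si](C)(C)C(C)(C)C | intermediate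
12 | (3R,5S,6E)-8-[(tert-butyldimethylsilyl)oxy]-5-hydroxy-N,N,3,7-tetramethyloct-6-enamide | CN(C)C(=O)C[C@H](C)C[C@H](O)/C=C(\C)CO[Si](C)(C)C(C)(C)C | intermediate
13 | (3R,5S,6E)-8-[(tert-butyldimethylsilyl)oxy]-N,N,3,7-tetramethyl-5-[(triisopropylsilyl)oxy]oct-6-enamide | CN(C)C(=O)C[C@H](C)C[C@H](O[Si](C(C)C)(C(C)C)C(C)C)/C=C(\C)CO[Si](C)(C)C(C)(C)C | intermediate
14 | keteniminium triflate from 13 | C[N+](C)=C=C[C@H](C)C[C@H](O[Si](C(C)C)(C(C)C)C(C)C)/C=C(\C)CO[Si](C)(C)C(C)(C)C.[O-]S(=O)(=O)C(F)(F)F | intermediate
15 | cyclobutaniminium triflate (N,N-dimethyliminium of 16) | C[N+](C)=C1[C@@H]2[C@H](C)C[C@H](O[Si](C(C)C)(C(C)C)C(C)C)[C@H]1[C@]2(C)CO[Si](C)(C)C(C)(C)C.[O-]S(=O)(=O)C(F)(F)F | intermediate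
16 | 7-[(tert-butyldimethylsilyloxy)methyl]-4,7-dimethyl-2-[(triisopropylsilyl)oxy]bicyclo[3.1.1]heptan-6-one | O=C1[C@@H]2[C@H](C)C[C@H](O[Si](C(C)C)(C(C)C)C(C)C)[C@H]1[C@]2(C)CO[Si](C)(C)C(C)(C)C | intermediate
17 | 7-(hydroxymethyl)-4,7-dimethyl-2-[(triisopropylsilyl)oxy]bicyclo[3.1.1]heptan-6-one | O=C1[C@@H]2[C@H](C)C[C@H](O[Si](C(C)C)(C(C)C)C(C)C)[C@H]1[C@]2(C)CO | intermediate
18 | 4,7-dimethyl-6-oxo-2-[(triisopropylsilyl)oxy]bicyclo[3.1.1]heptane-7-carbaldehyde | O=C1[C@@H]2[C@H](C)C[C@H](O[Si](C(C)C)(C(C)C)C(C)C)[C@H]1[C@]2(C)C=O | intermediate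
19 | 3-methylbutan-2-one | CC(=O)C(C)C | starting material
20 | lithium enolate of 19 (methyl side) | [Li]OC(=C)C(C)C | intermediate
21 | lithium aldolate (C9 alkoxide, C7 ketone, open seven-membered ring) | O=C1[C@@H]2[C@H](C)C[C@H](O[Si](C(C)C)(C(C)C)C(C)C)[C@H]1[C@]2(C)C(O[Li])CC(=O)C(C)C | intermediate
22 | dilithio species (C9 alkoxide, C6 enolate) | O=C1[C@@H]2[C@H](C)C[C@H](O[Si](C(C)C)(C(C)C)C(C)C)[C@H]1[C@]2(C)C(O[Li])CC(O[Li])=C(C)C | intermediate
23 | 5,9-dihydroxy-1-(triisopropylsilyloxy)longipinan-7-one (C9 epimer mixture) | O=C1C(C)(C)[C@@]2(O)[C@@H]3[C@H](C)C[C@H](O[Si](C(C)C)(C(C)C)C(C)C)[C@H]2[C@]3(C)C(O)C1 | intermediate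
24 | C9 mesylate of 23 | O=C1C(C)(C)[C@@]2(O)[C@@H]3[C@H](C)C[C@H](O[Si](C(C)C)(C(C)C)C(C)C)[C@H]2[C@]3(C)C(OS(C)(=O)=O)C1 | intermediate
25 | 5-hydroxy-1-(triisopropylsilyloxy)longipin-8-en-7-one | O=C1C(C)(C)[C@@]2(O)[C@@H]3[C@H](C)C[C@H](O[Si](C(C)C)(C(C)C)C(C)C)[C@H]2[C@]3(C)C=C1 | intermediate
26 | (7R)-1-(triisopropylsilyloxy)longipin-8-ene-5,7-diol | O[C@H]1C(C)(C)[C@@]2(O)[C@@H]3[C@H](C)C[C@H](O[Si](C(C)C)(C(C)C)C(C)C)[C@H]2[C@]3(C)C=C1 | intermediate
27 | (7R)-7-(methoxymethoxy)-1-(triisopropylsilyloxy)longipin-8-en-5-ol | COCO[C@H]1C(C)(C)[C@@]2(O)[C@@H]3[C@H](C)C[C@H](O[Si](C(C)C)(C(C)C)C(C)C)[C@H]2[C@]3(C)C=C1 | intermediate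
28 | methyl (7R)-7-(methoxymethoxy)-1-(triisopropylsilyloxy)longipin-8-en-5-yl oxalate | COCO[C@H]1C(C)(C)[C@@]2(OC(=O)C(=O)OC)[C@@H]3[C@H](C)C[C@H](O[Si](C(C)C)(C(C)C)C(C)C)[C@H]2[C@]3(C)C=C1 | intermediate
29 | (7R)-7-(methoxymethoxy)-1-(triisopropylsilyloxy)longipin-8-ene | COCO[C@H]1C(C)(C)[C@H]2[C@@H]3[C@H](C)C[C@H](O[Si](C(C)C)(C(C)C)C(C)C)[C@H]2[C@]3(C)C=C1 | intermediate
30 | (7R)-7-(methoxymethoxy)longipin-8-en-1-ol | COCO[C@H]1C(C)(C)[C@H]2[C@@H]3[C@H](C)C[C@H](O)[C@H]2[C@]3(C)C=C1 | intermediate
31 | (7R)-7-(methoxymethoxy)longipin-8-en-1-one | COCO[C@H]1C(C)(C)[C@H]2[C@@H]3[C@H](C)CC(=O)[C@H]2[C@]3(C)C=C1 | intermediate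
32 | 8,9-dihydroxy-7-(methoxymethoxy)longipinan-1-one | O[C@@H]1[C@@H](OCOC)C(C)(C)[C@H]2[C@@H]3[C@H](C)CC(=O)[C@H]2[C@]3(C)[C@@H]1O | intermediate
33 | 7,8,9-trihydroxylongipinan-1-one | O[C@@H]1[C@@H](O)C(C)(C)[C@H]2[C@@H]3[C@H](C)CC(=O)[C@H]2[C@]3(C)[C@@H]1O | intermediate
34 | angelic acid, (Z)-2-methylbut-2-enoic acid | C/C=C(/C)C(=O)O | starting material
35 | angelic 2,4,6-trichlorobenzoic anhydride | C/C=C(/C)C(=O)OC(=O)c1c(Cl)cc(Cl)cc1Cl | intermediate
36 | 7,8,9-tris(angeloyloxy)longipinan-1-one, CNP0138097.1 | C/C=C(/C)C(=O)O[C@@H]1[C@@H](OC(=O)/C(C)=C\C)C(C)(C)[C@H]2[C@@H]3[C@H](C)CC(=O)[C@H]2[C@]3(C)[C@@H]1OC(=O)/C(C)=C\C | target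

Total step count: 23. Longest linear sequence: 20 steps (1 → 36 through steps 1, 4, 5–21 and 23; the branch from 3 through steps 2, 3, 5–21 and 23 is equally long; the acylating agent is made from 34 in step 22).

Steps most likely to fail

Step 12. The hindered lithium aldolate may revert by retro-aldol, the second deprotonation may occur at C8 instead of C6, or the equilibrium of the congested seven-ring aldol may be unfavourable. The fallback generates the C6 nucleophile by reduction instead of deprotonation and sets out from ketone 19 and aldehyde 18. Ketone 19 is brominated at its methine carbon (Br2, CH2Cl2) to 3-bromo-3-methylbutan-2-one F1, which is converted (Me3SiOTf, Et3N) into [(3-bromo-3-methylbut-1-en-2-yl)oxy]trimethylsilane F2. Mukaiyama aldol addition of F2 to 18 (BF3·OEt2, CH2Cl2, −78 °C) should give the C9 carbinol carrying the C7 ketone and a C6 bromide, bromo aldol F3. SmI2 in THF at −78 °C then reduces the C–Br bond to the samarium enolate, which closes C5–C6 in a Reformatsky-type aldol onto the cyclobutanone, and the route is rejoined at diol 23.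

Step 9. The keteniminium carbon may be captured by the C1 silyl ether oxygen with loss of the silyl group, or the cycloaddition may be sluggish because the alkene is flanked by two allylic oxygens. The fallback uses the neutral ketene in place of the keteniminium ion and sets out from hydroxy ester 11. Silylation (iPr3SiOTf, 2,6-lutidine) gives the TIPS ether methyl ester F4, and saponification (LiOH, THF/H2O) gives the acid F5. 1-Chloro-N,N,2-trimethylprop-1-en-1-amine converts F5 under neutral conditions into the acid chloride F6. Slow addition of F6 to Et3N in refluxing toluene generates ketene F7, whose intramolecular crossed [2+2] with the same alkene should give cyclobutanone 16, where the route is rejoined.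

Step 23. Angelate may isomerise to tiglate during a slow threefold acylation of two neopentyl-type and one flanked secondary hydroxyl, or acylation may stay incomplete. The fallback builds the Z alkenes after acylation and sets out from triol 33. Esterification with 2-[bis(2,2,2-trifluoroethoxy)phosphoryl]propanoic acid F8 (obtained by LiOH hydrolysis of its commercial methyl ester; DCC, DMAP, CH2Cl2) gives the tris(phosphonopropanoate) F9. A threefold Still–Gennari olefination (KN(SiMe3)2, 18-crown-6, THF, −78 °C, then acetaldehyde) should form the three (Z)-2-methylbut-2-enoates under kinetic control and arrive at target 36.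

Further compounds
F1 | step 12 | 3-bromo-3-methylbutan-2-one | CC(=O)C(C)(C)Br
F2 | step 12 | [(3-bromo-3-methylbut-1-en-2-yl)oxy]trimethylsilane | C=C(O[Si](C)(C)C)C(C)(C)Br
F3 | step 12 | bromo aldol (C9 carbinol, C7 ketone, C6 bromide; C9 epimer mixture) | O=C1[C@@H]2[C@H](C)C[C@H](O[Si](C(C)C)(C(C)C)C(C)C)[C@H]1[C@]2(C)C(O)CC(=O)C(C)(C)Br
F4 | step 9 | methyl (3R,5S,6E)-8-[(tert-butyldimethylsilyl)oxy]-3,7-dimethyl-5-[(triisopropylsilyl)oxy]oct-6-enoate | COC(=O)C[C@H](C)C[C@H](O[Si](C(C)C)(C(C)C)C(C)C)/C=C(\C)CO[Si](C)(C)C(C)(C)C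
F5 | step 9 | (3R,5S,6E)-8-[(tert-butyldimethylsilyl)oxy]-3,7-dimethyl-5-[(triisopropylsilyl)oxy]oct-6-enoic acid | OC(=O)C[C@H](C)C[C@H](O[Si](C(C)C)(C(C)C)C(C)C)/C=C(\C)CO[Si](C)(C)C(C)(C)C
F6 | step 9 | acid chloride of F5 | ClC(=O)C[C@H](C)C[C@H](O[Si](C(C)C)(C(C)C)C(C)C)/C=C(\C)CO[Si](C)(C)C(C)(C)C
F7 | step 9 | ketene from F6 | O=C=C[C@H](C)C[C@H](O[Si](C(C)C)(C(C)C)C(C)C)/C=C(\C)CO[Si](C)(C)C(C)(C)C
F8 | step 23 | 2-[bis(2,2,2-trifluoroethoxy)phosphoryl]propanoic acid | CC(C(=O)O)P(=O)(OCC(F)(F)F)OCC(F)(F)F
F9 | step 23 | 7,8,9-tris{2-[bis(2,2,2-trifluoroethoxy)phosphoryl]propanoyloxy}longipinan-1-one | CC(P(=O)(OCC(F)(F)F)OCC(F)(F)F)C(=O)O[C@@H]1[C@@H](OC(=O)C(C)P(=O)(OCC(F)(F)F)OCC(F)(F)F)C(C)(C)[C@H]2[C@@H]3[C@H](C)CC(=O)[C@H]2[C@]3(C)[C@@H]1OC(=O)C(C)P(=O)(OCC(F)(F)F)OCC(F)(F)F
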